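**Retrosynthetic overview**

1. Numbering: carbons C1–C15 run from the alkyne terminus. Ring A is the oxolane O–C3–C4–C5–C6, ring B the oxolane O–C4–C5–C6–C7 (A and B together are the 2,5-dioxabicyclo[2.2.1]heptane), ring C the oxane O–C9…C13.
2. Late disconnections: C1 by Ohira–Bestmann homologation; ring B and the C8–Br bond together by bromoetherification of a Z-C7=C8 alkene with the C4 hydroxyl; C10–Br and C12–Br by double SN2 on an all-cis diol.
3. Ring C comes from a furan (Achmatowicz rearrangement, then silane reduction of the hemiketal; C13 by catalytic ethylation), and the furan is joined to C8 by Sonogashira coupling.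
4. Ring A comes from an α-chiral allylsilane (C3–C4–C5) and ethyl glyoxylate (C6–C7) by a chelate-controlled [3+2] annulation that makes C5–C6 and O–C3 together. The enabling feature is the unsubstituted methylene C5 of ring A between C6–O and C4, with the C4 oxygen trans to the C3 substituent and cis to the C6 substituent. This is the pattern left by anti attack on the allylsilane and a 1,2-silyl shift, with silicon at C4 as a masked hydroxyl (later the ring B oxygen).
5. Ring order: A (step 4), C (steps 8–9), B (step 18). Only C3 (Cu catalysis) and C13 (Zn catalysis) are reagent-set; the other seven stereocentres are relayed.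

Key step: step 4

Remark: ethyl glyoxylate is used freshly cracked from its commercial toluene solution. TIPS = triisopropylsilyl. [A] = (2R,4R,5S)-4-(dimethylphenylsilyl)-5-[(triisopropylsilyloxy)methyl]oxolan-2-yl, the ring A unit attached through C6.

**Route**

Step 1
Reactants: 1 (Z)-but-2-ene-1,4-diol
Product: 2 (Z)-4-[(triisopropylsilyl)oxy]but-2-en-1-ol
Conditions: NaH (1.0 equiv), THF, 0 °C; then TIPSCl, 0 °C to rt
Reagents that add atoms: triisopropylsilyl chloride, CC(C)[Si](Cl)(C(C)C)C(C)C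
Why: The monosodium alkoxide of the symmetric diol is silylated once (Williamson-type O-silylation); no stereocentre is formed and the Z-alkene is untouched.

Step 2
Reactants: 2 (Z)-4-[(triisopropylsilyl)oxy]but-2-en-1-ol
Product: 3 diethyl (Z)-4-[(triisopropylsilyl)oxy]but-2-en-1-yl phosphate
Conditions: ClP(O)(OEt)2, pyridine, DMAP (cat.), CH2Cl2, 0 °C to rt
Reagents that add atoms: diethyl chlorophosphate, CCOP(=O)(Cl)OCC
Why: O-Phosphorylation of the primary allylic alcohol installs the leaving group for allylic substitution.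

Step 3
Reactants: 3 diethyl (Z)-4-[(triisopropylsilyl)oxy]but-2-en-1-yl phosphate
Product: 4 (S)-{[2-(dimethylphenylsilyl)but-3-en-1-yl]oxy}triisopropylsilane
Conditions: PhMe2Si–Bpin, CuCl (5 mol %), C2-symmetric chiral imidazolinium salt (NHC precursor, 6 mol %), NaOMe, THF, 0 °C
Reagents that add atoms: (dimethylphenylsilyl)boronic acid pinacol ester, C[Si](C)(c1ccccc1)B1OC(C)(C)C(C)(C)O1
Why: Copper-catalysed enantioselective allylic substitution (SN2', γ-selective) places silicon on the CH2OTIPS-bearing carbon, and the chiral NHC ligand (antipode chosen accordingly) should set this centre, the future C3, as S.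

Step 4
Reactants: 4 (S)-{[2-(dimethylphenylsilyl)but-3-en-1-yl]oxy}triisopropylsilane; 5 ethyl glyoxylate
Product: 6 ethyl (2R,4R,5S)-4-(dimethylphenylsilyl)-5-[(triisopropylsilyloxy)methyl]oxolane-2-carboxylate (ring A; 2,5-trans, silyl cis to the ester)
Conditions: SnCl4 (1.1 equiv), CH2Cl2, −78 °C (5 precomplexed, then 4)
Reagents that add atoms: none
Why: SnCl4 binds both carbonyl oxygens of 5; the terminal alkene carbon C5 of 4 attacks the aldehyde carbon C6 anti to the C3–Si bond (anti-SE2'), and the bridged β-silyl cation is opened at C3 by the tin alkoxide anti to silicon, so that silicon moves from C3 to C4. The closest known reaction type is the Lewis acid-promoted [3+2] annulation of α-chiral allylsilanes with aldehydes in its chelate-controlled form. Ring A closes by intramolecular backside opening of the three-membered siliranium ion at C3 (an epoxide-opening-type five-membered closure); no other ring forms. C3 is set by inversion of the silicon-bearing centre of (S)-4, C4 by the stereospecific silyl shift (silicon trans to the CH2OTIPS group), and C6 by the face of the chelated aldehyde, which in chelate-controlled annulations is the 2,5-trans mode that puts the C6 substituent cis to silicon. Note that non-chelated annulations of this type normally give the 2,5-cis ring, which could not be carried on to the bicycle, so chelation is essential here. The step also needs annulation to beat Sakurai-type loss of silicon and Peterson elimination of the β-silyloxy silane; the PhMe2Si group, the bulky non-coordinating TIPS ether and −78 °C should secure this.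

Step 5
Reactants: 6 ethyl (2R,4R,5S)-4-(dimethylphenylsilyl)-5-[(triisopropylsilyloxy)methyl]oxolane-2-carboxylate
Product: 8 {[(2S,3R,5R)-3-(dimethylphenylsilyl)-5-ethynyloxolan-2-yl]methoxy}triisopropylsilane, via oxolane-2-carbaldehyde 7 (not isolated)
Conditions: DIBAL-H, CH2Cl2, −78 °C; then MeOH, K2CO3, dimethyl (1-diazo-2-oxopropyl)phosphonate, −78 °C to rt
Reagents that add atoms: dimethyl (1-diazo-2-oxopropyl)phosphonate, COP(=O)(OC)C(=[N+]=[N-])C(C)=O
Why: DIBAL-H stops at the aluminium hemiacetal at −78 °C, and the aldehyde freed on methanolysis is trapped at once by the Seyferth–Gilbert homologation in its Ohira–Bestmann form, which should limit epimerisation at C6.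

Step 6
Reactants: 8 {[(2S,3R,5R)-3-(dimethylphenylsilyl)-5-ethynyloxolan-2-yl]methoxy}triisopropylsilane; 9 5-bromofuran-2-carbaldehyde
Product: 10 5-([A]ethynyl)furan-2-carbaldehyde
Conditions: Pd(PPh3)2Cl2 (2 mol %), CuI (4 mol %), Et3N, THF, rt
Reagents that add atoms: none
Why: Sonogashira coupling of the terminal alkyne with the electron-poor 2-bromofuran; both silanes and the aldehyde are inert.

Step 7
Reactants: 10 5-([A]ethynyl)furan-2-carbaldehyde
Product: 11 (R)-1-[5-([A]ethynyl)furan-2-yl]propan-1-ol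
Conditions: Et2Zn, (+)-DAIB (5 mol %), toluene, 0 °C; aq. NH4Cl
Reagents that add atoms: diethylzinc, CC[Zn]CC
Why: Amino alcohol-catalysed addition of diethylzinc to the aryl-type aldehyde is catalyst-controlled and should set C13 as R ((−)-DAIB gives S carbinols from aromatic aldehydes, hence the (+) antipode).

Step 8
Reactants: 11 (R)-1-[5-([A]ethynyl)furan-2-yl]propan-1-ol
Product: 12 (2R)-2-ethyl-6-hydroxy-6-([A]ethynyl)-2H-pyran-3(6H)-one (mixture at the hemiketal carbon)
Conditions: NBS, NaHCO3, NaOAc, THF/H2O (4:1), 0 °C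
Reagents that add atoms: water, O
Why: Achmatowicz rearrangement: oxidation of the furan by NBS/water and recyclisation of the ene-dione onto the carbinol oxygen dearomatise the furan to the pyranone hemiketal, with C13 retained.

Step 9
Reactants: 12 (2R)-2-ethyl-6-hydroxy-6-([A]ethynyl)-2H-pyran-3(6H)-one
Product: 13 (2R,6R)-2-ethyl-6-([A]ethynyl)-2H-pyran-3(6H)-one (2,6-cis)
Conditions: Et3SiH, TFA, CH2Cl2, −40 to 0 °C
Reagents that add atoms: none
Why: Ionic hydrogenation: axial hydride attack on the half-chair oxocarbenium ion, whose ethyl group is pseudoequatorial, should give the 2,6-cis ring (C9 set by C13).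

Step 10
Reactants: 13 (2R,6R)-2-ethyl-6-([A]ethynyl)-2H-pyran-3(6H)-one
Product: 14 (2R,3S,6R)-2-ethyl-6-([A]ethynyl)-3,6-dihydro-2H-pyran-3-ol (hydroxyl trans to ethyl)
Conditions: NaBH4, CeCl3·7H2O, MeOH, −78 °C
Reagents that add atoms: none
Why: Luche reduction: 1,2-selective axial hydride delivery to the enone should give the pseudoequatorial C12 alcohol, trans to the ethyl group.

Step 11
Reactants: 14 (2R,3S,6R)-2-ethyl-6-([A]ethynyl)-3,6-dihydro-2H-pyran-3-ol
Product: 15 (2R,3R,6R)-2-ethyl-6-([A]ethynyl)-3,6-dihydro-2H-pyran-3-yl 4-nitrobenzoate (ester cis to ethyl)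
Conditions: 4-nitrobenzoic acid, PPh3, DIAD, THF, 0 °C to rt
Reagents that add atoms: 4-nitrobenzoic acid, O=C(O)c1ccc([N+](=O)[O-])cc1
Why: Mitsunobu reaction: SN2 displacement of the activated allylic alcohol by the carboxylate inverts C12.

Step 12
Reactants: 15 (2R,3R,6R)-2-ethyl-6-([A]ethynyl)-3,6-dihydro-2H-pyran-3-yl 4-nitrobenzoate
Product: 16 (2R,3R,6R)-2-ethyl-6-([A]ethynyl)-3,6-dihydro-2H-pyran-3-ol (hydroxyl cis to ethyl)
Conditions: K2CO3 (cat.), MeOH, 0 °C to rt
Reagents that add atoms: none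
Why: Base-catalysed transesterification frees the C12 alcohol, now pseudoaxial and cis to ethyl.

Step 13
Reactants: 16 (2R,3R,6R)-2-ethyl-6-([A]ethynyl)-3,6-dihydro-2H-pyran-3-ol
Product: 17 all-cis epoxy alcohol: the C10–C11 epoxide of 16 on the face of the C12 hydroxyl (ethyl, hydroxyl, epoxide and alkynyl group all on one face of ring C)
Conditions: VO(acac)2 (cat.), t-BuOOH, CH2Cl2, 0 °C to rt
Reagents that add atoms: tert-butyl hydroperoxide, CC(C)(C)OO
Why: Vanadium-catalysed hydroxyl-directed epoxidation delivers oxygen syn to the pseudoaxial C12 hydroxyl, which sets C10 and C11; the alkyne is inert.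

Step 14
Reactants: 17 all-cis epoxy alcohol
Product: 18 (2R,3R,5S,6S)-2-ethyl-6-([A]ethynyl)oxane-3,5-diol (all-cis; both hydroxyls axial)
Conditions: LiAlH4, THF, 0 °C
Reagents that add atoms: none
Why: Hydride opens the epoxide trans-diaxially (Fürst–Plattner rule) at C11, which leaves the C10 oxygen axial and gives the all-cis 1,3-diol.

Step 15
Reactants: 18 (2R,3R,5S,6S)-2-ethyl-6-([A]ethynyl)oxane-3,5-diol
Product: 20 (2R,3S,5R,6S)-3,5-dibromo-2-ethyl-6-([A]ethynyl)oxane (all substituents equatorial), via bis-triflate 19 (not isolated)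
Conditions: Tf2O, pyridine, CH2Cl2, −20 °C; then n-Bu4NBr, toluene, rt to 40 °C
Reagents that add atoms: tetrabutylammonium bromide, CCCC[N+](CCCC)(CCCC)CCCC.[Br-]
Why: Both axial triflates, gauche to the ring oxygen and so shielded from its participation, should undergo SN2 displacement by bromide with inversion to give the C10,C12-diequatorial dibromide.

Step 16
Reactants: 20 (2R,3S,5R,6S)-3,5-dibromo-2-ethyl-6-([A]ethynyl)oxane
Product: 21 (2S,3R,5R)-5-{[(2S,3R,5S,6R)-3,5-dibromo-6-ethyloxan-2-yl]ethynyl}-2-[(triisopropylsilyloxy)methyl]oxolan-3-ol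
Conditions: KBr, AcOOH, NaOAc, AcOH, rt
Reagents that add atoms: peracetic acid, CC(=O)OO
Why: Fleming–Tamao oxidation: ipso-bromodesilylation of the phenyl group and peracid-induced 1,2-shift of C4 from silicon to oxygen replace silicon by hydroxyl with retention at C4; the alkyne, deactivated by two propargylic oxygens, and the TIPS ether should persist.

Step 17
Reactants: 21 (2S,3R,5R)-5-{[(2S,3R,5S,6R)-3,5-dibromo-6-ethyloxan-2-yl]ethynyl}-2-[(triisopropylsilyloxy)methyl]oxolan-3-ol
Product: 22 (2S,3R,5R)-5-{(Z)-2-[(2S,3R,5S,6R)-3,5-dibromo-6-ethyloxan-2-yl]ethenyl}-2-[(triisopropylsilyloxy)methyl]oxolan-3-ol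
Conditions: H2 (1 atm), Pd/CaCO3 poisoned with Pb(OAc)2 (Lindlar catalyst), quinoline, EtOAc, rt
Reagents that add atoms: none
Why: Lindlar semi-hydrogenation adds hydrogen cis and stops at the Z-alkene; secondary alkyl bromides should not be hydrogenolysed on the poisoned catalyst.

Step 18
Reactants: 22 (2S,3R,5R)-5-{(Z)-2-[(2S,3R,5S,6R)-3,5-dibromo-6-ethyloxan-2-yl]ethenyl}-2-[(triisopropylsilyloxy)methyl]oxolan-3-ol
Product: 23 TIPS ether of the bicyclic tribromide: the target skeleton (3S,4R,6R,7S,8R,9R,10R,12S,13R) with CH2OTIPS at C3 in place of the ethynyl group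
Conditions: NBS, MeCN, −20 to 0 °C, dark
Reagents that add atoms: N-bromosuccinimide, O=C1CCC(=O)N1Br
Why: Bromoetherification: the C4 hydroxyl opens the bromonium ion of the Z-alkene at C7 in a 5-exo anti addition, so the Z geometry becomes the 7S,8R pair, and closure with C8 endo is expected because the exo mode forces C9 against the C5 methylene bridge.

Step 19
Reactants: 23 TIPS ether of the bicyclic tribromide
Product: 24 bicyclic tribromide primary alcohol (CH2OH at C3)
Conditions: TBAF, AcOH, THF, 0 °C to rt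
Reagents that add atoms: none
Why: Fluoride cleaves the Si–O bond of the TIPS ether, and acetic acid buffering should protect the secondary bromides from elimination.

Step 20
Reactants: 24 bicyclic tribromide primary alcohol
Product: 25 bicyclic tribromide aldehyde (exo CHO at C3)
Conditions: Dess–Martin periodinane, CH2Cl2, 0 °C to rt
Reagents that add atoms: none
Why: Dess–Martin oxidation of the primary alcohol under neutral conditions should give the aldehyde without epimerisation at C3.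

Step 21
Reactants: 25 bicyclic tribromide aldehyde
Product: 26 (3S,4R,6R,7S,8R,9R,10R,12S,13R)-8,10,12-tribromo-3,6:4,7:9,13-triepoxypentadec-1-yne (target)
Conditions: dimethyl (1-diazo-2-oxopropyl)phosphonate, K2CO3, MeOH, 0 °C to rt
Reagents that add atoms: dimethyl (1-diazo-2-oxopropyl)phosphonate, COP(=O)(OC)C(=[N+]=[N-])C(C)=O
Why: Seyferth–Gilbert homologation with the Ohira–Bestmann reagent converts the aldehyde into the terminal alkyne under mild carbonate conditions, C3 keeping the less hindered exo configuration.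

**Compound list**

1 | (Z)-but-2-ene-1,4-diol | OC/C=C\CO | starting material
2 | (Z)-4-[(triisopropylsilyl)oxy]but-2-en-1-ol | OC/C=C\CO[Si](C(C)C)(C(C)C)C(C)C | intermediate
3 | diethyl (Z)-4-[(triisopropylsilyl)oxy]but-2-en-1-yl phosphate | CCOP(=O)(OCC)OC/C=C\CO[Si](C(C)C)(C(C)C)C(C)C | intermediate
4 | (S)-{[2-(dimethylphenylsilyl)but-3-en-1-yl]oxy}triisopropylsilane | C=C[C@H]([Si](C)(C)c1ccccc1)CO[Si](C(C)C)(C(C)C)C(C)C | intermediate
5 | ethyl glyoxylate | CCOC(=O)C=O | starting material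
6 | ethyl (2R,4R,5S)-4-(dimethylphenylsilyl)-5-[(triisopropylsilyloxy)methyl]oxolane-2-carboxylate | CC(C)[Si](C(C)C)(C(C)C)OC[C@@H]1O[C@@H](C(=O)OCC)C[C@H]1[Si](C)(C)c1ccccc1 | intermediate
7 | (2R,4R,5S)-4-(dimethylphenylsilyl)-5-[(triisopropylsilyloxy)methyl]oxolane-2-carbaldehyde | CC(C)[Si](C(C)C)(C(C)C)OC[C@@H]1O[C@@H](C=O)C[C@H]1[Si](C)(C)c1ccccc1 | intermediate
8 | {[(2S,3R,5R)-3-(dimethylphenylsilyl)-5-ethynyloxolan-2-yl]methoxy}triisopropylsilane | CC(C)[Si](C(C)C)(C(C)C)OC[C@@H]1O[C@@H](C#C)C[C@H]1[Si](C)(C)c1ccccc1 | intermediate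
9 | 5-bromofuran-2-carbaldehyde | O=Cc1ccc(Br)o1 | starting material
10 | 5-([A]ethynyl)furan-2-carbaldehyde | CC(C)[Si](C(C)C)(C(C)C)OC[C@@H]1O[C@@H](C#Cc2ccc(C=O)o2)C[C@H]1[Si](C)(C)c1ccccc1 | intermediate
11 | (R)-1-[5-([A]ethynyl)furan-2-yl]propan-1-ol | CC(C)[Si](C(C)C)(C(C)C)OC[C@@H]1O[C@@H](C#Cc2ccc([C@H](O)CC)o2)C[C@H]1[Si](C)(C)c1ccccc1 | intermediate
12 | (2R)-2-ethyl-6-hydroxy-6-([A]ethynyl)-2H-pyran-3(6H)-one | CC(C)[Si](C(C)C)(C(C)C)OC[C@@H]1O[C@@H](C#CC2(O)O[C@H](CC)C(=O)C=C2)C[C@H]1[Si](C)(C)c1ccccc1 | intermediate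
13 | (2R,6R)-2-ethyl-6-([A]ethynyl)-2H-pyran-3(6H)-one | CC(C)[Si](C(C)C)(C(C)C)OC[C@@H]1O[C@@H](C#C[C@@H]2O[C@H](CC)C(=O)C=C2)C[C@H]1[Si](C)(C)c1ccccc1 | intermediate
14 | (2R,3S,6R)-2-ethyl-6-([A]ethynyl)-3,6-dihydro-2H-pyran-3-ol | CC(C)[Si](C(C)C)(C(C)C)OC[C@@H]1O[C@@H](C#C[C@@H]2O[C@H](CC)[C@@H](O)C=C2)C[C@H]1[Si](C)(C)c1ccccc1 | intermediate
15 | (2R,3R,6R)-2-ethyl-6-([A]ethynyl)-3,6-dihydro-2H-pyran-3-yl 4-nitrobenzoate | CC(C)[Si](C(C)C)(C(C)C)OC[C@@H]1O[C@@H](C#C[C@@H]2O[C@H](CC)[C@H](OC(=O)c3ccc([N+](=O)[O-])cc3)C=C2)C[C@H]1[Si](C)(C)c1ccccc1 | intermediate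
16 | (2R,3R,6R)-2-ethyl-6-([A]ethynyl)-3,6-dihydro-2H-pyran-3-ol | CC(C)[Si](C(C)C)(C(C)C)OC[C@@H]1O[C@@H](C#C[C@@H]2O[C@H](CC)[C@H](O)C=C2)C[C@H]1[Si](C)(C)c1ccccc1 | intermediate
17 | all-cis C10–C11 epoxide of 16 | CC(C)[Si](C(C)C)(C(C)C)OC[C@@H]1O[C@@H](C#C[C@@H]2O[C@H](CC)[C@H](O)[C@@H]3O[C@H]23)C[C@H]1[Si](C)(C)c1ccccc1 | intermediate
18 | (2R,3R,5S,6S)-2-ethyl-6-([A]ethynyl)oxane-3,5-diol | CC(C)[Si](C(C)C)(C(C)C)OC[C@@H]1O[C@@H](C#C[C@@H]2O[C@H](CC)[C@H](O)C[C@@H]2O)C[C@H]1[Si](C)(C)c1ccccc1 | intermediate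
19 | bis(trifluoromethanesulfonate) of 18 | CC(C)[Si](C(C)C)(C(C)C)OC[C@@H]1O[C@@H](C#C[C@@H]2O[C@H](CC)[C@H](OS(=O)(=O)C(F)(F)F)C[C@@H]2OS(=O)(=O)C(F)(F)F)C[C@H]1[Si](C)(C)c1ccccc1 | intermediate
20 | (2R,3S,5R,6S)-3,5-dibromo-2-ethyl-6-([A]ethynyl)oxane | CC(C)[Si](C(C)C)(C(C)C)OC[C@@H]1O[C@@H](C#C[C@@H]2O[C@H](CC)[C@@H](Br)C[C@H]2Br)C[C@H]1[Si](C)(C)c1ccccc1 | intermediate
21 | (2S,3R,5R)-5-{[(2S,3R,5S,6R)-3,5-dibromo-6-ethyloxan-2-yl]ethynyl}-2-[(triisopropylsilyloxy)methyl]oxolan-3-ol | CC(C)[Si](C(C)C)(C(C)C)OC[C@@H]1O[C@@H](C#C[C@@H]2O[C@H](CC)[C@@H](Br)C[C@H]2Br)C[C@H]1O | intermediate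
22 | (2S,3R,5R)-5-{(Z)-2-[(2S,3R,5S,6R)-3,5-dibromo-6-ethyloxan-2-yl]ethenyl}-2-[(triisopropylsilyloxy)methyl]oxolan-3-ol | CC(C)[Si](C(C)C)(C(C)C)OC[C@@H]1O[C@@H](/C=C\[C@@H]2O[C@H](CC)[C@@H](Br)C[C@H]2Br)C[C@H]1O | intermediate
23 | TIPS ether of the bicyclic tribromide (CH2OTIPS at C3) | CC(C)[Si](C(C)C)(C(C)C)OC[C@@H]1O[C@@H]2C[C@H]1O[C@@H]2[C@@H](Br)[C@@H]1O[C@H](CC)[C@@H](Br)C[C@H]1Br | intermediate
24 | bicyclic tribromide primary alcohol (CH2OH at C3) | OC[C@@H]1O[C@@H]2C[C@H]1O[C@@H]2[C@@H](Br)[C@@H]1O[C@H](CC)[C@@H](Br)C[C@H]1Br | intermediate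
25 | bicyclic tribromide aldehyde (CHO at C3) | O=C[C@@H]1O[C@@H]2C[C@H]1O[C@@H]2[C@@H](Br)[C@@H]1O[C@H](CC)[C@@H](Br)C[C@H]1Br | intermediate
26 | (3S,4R,6R,7S,8R,9R,10R,12S,13R)-8,10,12-tribromo-3,6:4,7:9,13-triepoxypentadec-1-yne | C#C[C@@H]1O[C@@H]2C[C@H]1O[C@@H]2[C@@H](Br)[C@@H]1O[C@H](CC)[C@@H](Br)C[C@H]1Br | target

**Step count and risks**

Total step count: 21. Longest linear sequence: 21 steps (from 1; 5 and 9 are commercial and enter directly).

Steps most likely to fail:

1. Step 4. Desilylative Sakurai-type allylation or oligomerisation of the very electrophilic glyoxylate may outrun ring closure, and weak chelate control would leak to the 2,5-cis ring. The fallback changes the C6–C7 building block and the oxidation level at C7. It sets out from 4, which is annulated under SnCl4 with benzyloxyacetaldehyde, the α-alkoxy aldehyde class for which chelate-controlled trans annulation is established, to give {[(2S,3R,5R)-5-(benzyloxymethyl)-3-(dimethylphenylsilyl)oxolan-2-yl]methoxy}triisopropylsilane F1. Hydrogenolysis (H2, Pd(OH)2/C, EtOAc) gives [(2R,4R,5S)-4-(dimethylphenylsilyl)-5-[(triisopropylsilyloxy)methyl]oxolan-2-yl]methanol F2. Dess–Martin oxidation of F2 gives 7, where the route is rejoined (second stage of step 5).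

2. Step 18. Poor facial selectivity in bromonium capture (C8 exo instead of endo) or competing 6-endo closure. The fallback sets C7 and C8 by hydroxyl-directed epoxidation and SN2 chemistry instead. It sets out from 21. Trans-selective hydrogenation (H2, [Cp*Ru(cod)Cl], AgOTf, CH2Cl2) gives the (E)-alkene isomer of 22, F3. VO(acac)2/t-BuOOH epoxidation directed by the homoallylic C4 hydroxyl gives the trans C7–C8 epoxide F4. Camphorsulfonic acid induces 5-exo opening at C7 with inversion to give the bicyclic C8 alcohol F5, whose C8 is epimeric to the bromide position. Appel bromination with inversion (CBr4, P(n-Oct)3, toluene, 70 °C) converts F5 into 23.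

3. Step 15. E2 elimination toward C11 or stalling after the first displacement on the 1,3-diaxial bis-triflate. The fallback brings in the two bromides one at a time. It sets out from 18. SO2Cl2/pyridine (CH2Cl2, −78 °C) gives the C10,C12 cyclic sulfate F6. LiBr in THF opens it at C12 with inversion to give the lithium C10 sulfate monoester F7 (attack at C10 would converge on the same end product). Aqueous H2SO4 (cat.) hydrolyses it to the C12-bromo C10-alcohol F8. A single Appel bromination with inversion (CBr4, P(n-Oct)3) gives 20.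

**Further compounds**

F1 | step 4 | {[(2S,3R,5R)-5-(benzyloxymethyl)-3-(dimethylphenylsilyl)oxolan-2-yl]methoxy}triisopropylsilane | CC(C)[Si](C(C)C)(C(C)C)OC[C@@H]1O[C@@H](COCc2ccccc2)C[C@H]1[Si](C)(C)c1ccccc1
F2 | step 4 | [(2R,4R,5S)-4-(dimethylphenylsilyl)-5-[(triisopropylsilyloxy)methyl]oxolan-2-yl]methanol | CC(C)[Si](C(C)C)(C(C)C)OC[C@@H]1O[C@@H](CO)C[C@H]1[Si](C)(C)c1ccccc1
F3 | step 18 | (E)-alkene isomer of 22 | CC(C)[Si](C(C)C)(C(C)C)OC[C@@H]1O[C@@H](/C=C/[C@@H]2O[C@H](CC)[C@@H](Br)C[C@H]2Br)C[C@H]1O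
F4 | step 18 | trans C7–C8 epoxide of F3 | CC(C)[Si](C(C)C)(C(C)C)OC[C@@H]1O[C@@H]([C@H]3O[C@@H]3[C@@H]2O[C@H](CC)[C@@H](Br)C[C@H]2Br)C[C@H]1O
F5 | step 18 | bicyclic C8 alcohol (C8 epimeric to the bromide of 23) | CC(C)[Si](C(C)C)(C(C)C)OC[C@@H]1O[C@@H]2C[C@H]1O[C@@H]2[C@H](O)[C@@H]1O[C@H](CC)[C@@H](Br)C[C@H]1Br
F6 | step 15 | C10,C12 cyclic sulfate of 18 | CC(C)[Si](C(C)C)(C(C)C)OC[C@@H]1O[C@@H](C#C[C@@H]2O[C@H](CC)[C@H]3C[C@@H]2OS(=O)(=O)O3)C[C@H]1[Si](C)(C)c1ccccc1
F7 | step 15 | lithium C10 sulfate monoester of the C12 bromide | CC(C)[Si](C(C)C)(C(C)C)OC[C@@H]1O[C@@H](C#C[C@@H]2O[C@H](CC)[C@@H](Br)C[C@@H]2OS(=O)(=O)[O-])C[C@H]1[Si](C)(C)c1ccccc1.[Li+]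
F8 | step 15 | C12-bromo C10-alcohol | CC(C)[Si](C(C)C)(C(C)C)OC[C@@H]1O[C@@H](C#C[C@@H]2O[C@H](CC)[C@@H](Br)C[C@@H]2O)C[C@H]1[Si](C)(C)c1ccccc1
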